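**Reading of the target (one assumption):** the SMILES encodes the all-cis (1R,2R,3R) indane, with the 4-hydroxybenzoyl, 4-hydroxyphenyl and 3,5-dihydroxyphenyl groups on one face; that isomer is the one made. The route is a proposal built from precedented reaction types and has not been run.

## Retrosynthetic overview

1. Target 18 ⇐ one-pot hydrogenation/hydrogenolysis of the pentabenzyl 3-aroyl-1,2-diaryl-1H-indene 16. H2 adds anti to the existing aryl-bearing stereocentre, which sets C1 and C2 all-cis, and the five phenols are freed last under neutral conditions.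
2. 16 ⇐ enol triflate 13 + CO + aryl stannane 15 (carbonylative Stille). 13 ⇐ 2,3-diarylindanone 11 ⇐ Pd α-arylation of 3-arylindanone 9 with aryl bromide 10.
3. 9 ⇐ (R)-3-arylindanone 7 (methyl → benzyl exchange) ⇐ (R)-indenol 5 by stereospecific 1,3-hydrogen shift ⇐ achiral indenone 4 by ketoreductase reduction (the only catalyst-controlled stereocentre).
4. 4 ⇐ acid cyclisation of ynone 3 ⇐ acid chloride 1 + alkyne 2 (acyl Sonogashira).
5. Ring order: all four benzene rings are bought; the only ring formed is the five-membered ring (step 2).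

## Route

**Step 1**
Reactants: 1 3,5-dimethoxybenzoyl chloride; 2 1-ethynyl-3,5-dimethoxybenzene
Product: 3 1,3-bis(3,5-dimethoxyphenyl)prop-2-yn-1-one
Conditions: PdCl2(PPh3)2 (2 mol%), CuI (4 mol%), Et3N, THF, rt
Reagents that add atoms: none
Why: Acyl Sonogashira coupling of an aroyl chloride with a terminal aryl alkyne gives the achiral ynone directly.

**Step 2**
Reactants: 3 1,3-bis(3,5-dimethoxyphenyl)prop-2-yn-1-one
Product: 4 3-(3,5-dimethoxyphenyl)-4,6-dimethoxy-1H-inden-1-one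
Conditions: TfOH (5 equiv), CH2Cl2, 0 °C → rt
Reagents that add atoms: none
Why: Acid-mediated intramolecular hydroarylation (Nazarov-type closure of the O-protonated aryl ynone) by the ring carbon ortho/para to the two methoxy groups gives the achiral 3-arylindenone with no stereocentre formed.

**Step 3**
Reactants: 4 3-(3,5-dimethoxyphenyl)-4,6-dimethoxy-1H-inden-1-one
Product: 5 (1R)-3-(3,5-dimethoxyphenyl)-4,6-dimethoxy-1H-inden-1-ol
Conditions: (R)-selective ketoreductase (KRED, NADPH-dependent, chosen from a screening panel), NADP+ (cat.), i-PrOH, phosphate buffer pH 7/DMSO, 30 °C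
Reagents that add atoms: none
Why: Enzymatic asymmetric 1,2-reduction of the prochiral enone carbonyl (ketoreductase, hydride from NADPH to one enantiotopic face) creates the first stereocentre, C1-OH (R), without touching the C=C.

**Step 4**
Reactants: 5 (1R)-3-(3,5-dimethoxyphenyl)-4,6-dimethoxy-1H-inden-1-ol
Product: 7 (3R)-3-(3,5-dimethoxyphenyl)-4,6-dimethoxy-2,3-dihydro-1H-inden-1-one, via (1R)-1-(3,5-dimethoxyphenyl)-5,7-dimethoxy-1H-inden-3-ol (enol) 6 (not isolated)
Conditions: DABCO (0.2 equiv), Et3N, THF, 60 °C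
Reagents that add atoms: none
Why: Amine-mediated suprafacial 1,3-prototropic shift through a tight ion pair hands the C1 hydrogen to C3 on the same face, so (1R)-5 gives the (3R)-indanone by chirality transfer after enol–keto tautomerisation.

**Step 5**
Reactants: 7 (3R)-3-(3,5-dimethoxyphenyl)-4,6-dimethoxy-2,3-dihydro-1H-inden-1-one
Product: 8 (3R)-3-(3,5-dihydroxyphenyl)-4,6-dihydroxy-2,3-dihydro-1H-inden-1-one
Conditions: BBr3 (8 equiv), CH2Cl2, −78 °C → rt; then MeOH/H2O
Reagents that add atoms: none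
Why: Lewis-acid ether cleavage (BBr3 demethylation) is done here because C3 is not enolisable in this ketone, whereas the final all-cis α-keto centre would not tolerate it.

**Step 6**
Reactants: 8 (3R)-3-(3,5-dihydroxyphenyl)-4,6-dihydroxy-2,3-dihydro-1H-inden-1-one
Product: 9 (3R)-4,6-bis(benzyloxy)-3-[3,5-bis(benzyloxy)phenyl]-2,3-dihydro-1H-inden-1-one
Conditions: BnBr (4.4 equiv), K2CO3, DMF, rt
Reagents that add atoms: benzyl bromide BrCc1ccccc1
Why: Williamson O-benzylation of the four phenols installs groups that the final hydrogenation removes under neutral conditions.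

**Step 7**
Reactants: 9 (3R)-4,6-bis(benzyloxy)-3-[3,5-bis(benzyloxy)phenyl]-2,3-dihydro-1H-inden-1-one; 10 1-(benzyloxy)-4-bromobenzene
Product: 11 (2R,3R)-4,6-bis(benzyloxy)-3-[3,5-bis(benzyloxy)phenyl]-2-[4-(benzyloxy)phenyl]-2,3-dihydro-1H-inden-1-one (2,3-trans)
Conditions: Pd(OAc)2 (5 mol%), t-Bu3P·HBF4 (10 mol%), NaOtBu, toluene, 70 °C
Reagents that add atoms: none
Why: Pd-catalysed ketone α-arylation (Buchwald–Hartwig type) gives the thermodynamic trans isomer and leaves the non-acidic C3 centre untouched; the C2 configuration is erased in step 8 anyway.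

**Step 8**
Reactants: 11 (2R,3R)-4,6-bis(benzyloxy)-3-[3,5-bis(benzyloxy)phenyl]-2-[4-(benzyloxy)phenyl]-2,3-dihydro-1H-inden-1-one
Product: 13 (1R)-5,7-bis(benzyloxy)-1-[3,5-bis(benzyloxy)phenyl]-2-[4-(benzyloxy)phenyl]-1H-inden-3-yl trifluoromethanesulfonate, via sodium (1S)-5,7-bis(benzyloxy)-1-[3,5-bis(benzyloxy)phenyl]-2-[4-(benzyloxy)phenyl]-1H-inden-3-olate 12 (not isolated)
Conditions: NaHMDS (1.0 equiv), THF, −78 °C; then PhNTf2, −78 → 0 °C
Reagents that add atoms: N-phenylbis(trifluoromethanesulfonimide) O=S(=O)(N(c1ccccc1)S(=O)(=O)C(F)(F)F)C(F)(F)F; sodium hexamethyldisilazide C[Si](C)(C)[N-][Si](C)(C)C.[Na+] (sodium, in 12 only)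
Why: Enolate O-triflation with exactly one equivalent of base at low temperature keeps the aryl-bearing sp3 centre from being deprotonated; the R/S label changes through 12, 13 and 16 only reflect CIP priorities, not the spatial arrangement.

**Step 9**
Reactants: 10 1-(benzyloxy)-4-bromobenzene
Product: 15 tributyl[4-(benzyloxy)phenyl]stannane, via [4-(benzyloxy)phenyl]lithium 14 (not isolated)
Conditions: n-BuLi, THF, −78 °C; then Bu3SnCl, −78 °C → rt
Reagents that add atoms: tributyltin chloride CCCC[Sn](Cl)(CCCC)CCCC; n-butyllithium [Li]CCCC (lithium, in 14 only)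
Why: Bromine–lithium exchange followed by stannylation gives the aryl donor for a base-free coupling.

**Step 10**
Reactants: 13 (1R)-5,7-bis(benzyloxy)-1-[3,5-bis(benzyloxy)phenyl]-2-[4-(benzyloxy)phenyl]-1H-inden-3-yl trifluoromethanesulfonate; 15 tributyl[4-(benzyloxy)phenyl]stannane
Product: 16 [(1S)-5,7-bis(benzyloxy)-1-[3,5-bis(benzyloxy)phenyl]-2-[4-(benzyloxy)phenyl]-1H-inden-3-yl][4-(benzyloxy)phenyl]methanone
Conditions: Pd(PPh3)4 (5 mol%), LiCl (3 equiv), CO (3 atm), THF, 60 °C; work-up without base, KF or amine (tin removed by MeCN/hexane partition)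
Reagents that add atoms: carbon monoxide [C-]#[O+]
Why: Carbonylative Stille coupling (oxidative addition, CO insertion, Sn→Pd transmetalation) forms the aryl ketone under neutral conditions, which matters because the sp3 C–H of 16 is a strong carbon acid.

**Step 11**
Reactants: 16 [(1S)-5,7-bis(benzyloxy)-1-[3,5-bis(benzyloxy)phenyl]-2-[4-(benzyloxy)phenyl]-1H-inden-3-yl][4-(benzyloxy)phenyl]methanone
Product: 18 [(1R,2R,3R)-3-(3,5-dihydroxyphenyl)-4,6-dihydroxy-2-(4-hydroxyphenyl)-2,3-dihydro-1H-inden-1-yl](4-hydroxyphenyl)methanone, via [(1S)-1-(3,5-dihydroxyphenyl)-5,7-dihydroxy-2-(4-hydroxyphenyl)-1H-inden-3-yl](4-hydroxyphenyl)methanone 17 (not isolated)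
Conditions: H2 (4 atm), 10% Pd/C, EtOAc–MeOH (1:1), rt; filter and concentrate, no acid or base
Reagents that add atoms: none
Why: Heterogeneous syn hydrogenation of the tetrasubstituted enone from the face opposite the 3,5-dioxyphenyl group puts both new hydrogens cis to the existing one (all-cis C1, C2, C3), with concurrent O-benzyl hydrogenolysis, so the epimerisable α-keto centre never meets acid or base.

## Compound list

1 | 3,5-dimethoxybenzoyl chloride | COc1cc(OC)cc(C(=O)Cl)c1 | starting material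
2 | 1-ethynyl-3,5-dimethoxybenzene | C#Cc1cc(OC)cc(OC)c1 | starting material
3 | 1,3-bis(3,5-dimethoxyphenyl)prop-2-yn-1-one | O=C(C#Cc1cc(OC)cc(OC)c1)c1cc(OC)cc(OC)c1 | intermediate
4 | 3-(3,5-dimethoxyphenyl)-4,6-dimethoxy-1H-inden-1-one | O=C1C=C(c2cc(OC)cc(OC)c2)c2c(OC)cc(OC)cc21 | intermediate
5 | (1R)-3-(3,5-dimethoxyphenyl)-4,6-dimethoxy-1H-inden-1-ol | O[C@@H]1C=C(c2cc(OC)cc(OC)c2)c2c(OC)cc(OC)cc21 | intermediate
6 | (1R)-1-(3,5-dimethoxyphenyl)-5,7-dimethoxy-1H-inden-3-ol (enol) | OC1=C[C@H](c2cc(OC)cc(OC)c2)c2c(OC)cc(OC)cc21 | intermediate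
7 | (3R)-3-(3,5-dimethoxyphenyl)-4,6-dimethoxy-2,3-dihydro-1H-inden-1-one | O=C1C[C@H](c2cc(OC)cc(OC)c2)c2c(OC)cc(OC)cc21 | intermediate
8 | (3R)-3-(3,5-dihydroxyphenyl)-4,6-dihydroxy-2,3-dihydro-1H-inden-1-one | O=C1C[C@H](c2cc(O)cc(O)c2)c2c(O)cc(O)cc21 | intermediate
9 | (3R)-4,6-bis(benzyloxy)-3-[3,5-bis(benzyloxy)phenyl]-2,3-dihydro-1H-inden-1-one | O=C1C[C@H](c2cc(OCc3ccccc3)cc(OCc3ccccc3)c2)c2c(OCc3ccccc3)cc(OCc3ccccc3)cc21 | intermediate
10 | 1-(benzyloxy)-4-bromobenzene | Brc1ccc(OCc2ccccc2)cc1 | starting material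
11 | (2R,3R)-4,6-bis(benzyloxy)-3-[3,5-bis(benzyloxy)phenyl]-2-[4-(benzyloxy)phenyl]-2,3-dihydro-1H-inden-1-one | O=C1[C@@H](c2ccc(OCc3ccccc3)cc2)[C@H](c2cc(OCc3ccccc3)cc(OCc3ccccc3)c2)c2c(OCc3ccccc3)cc(OCc3ccccc3)cc21 | intermediate
12 | sodium (1S)-5,7-bis(benzyloxy)-1-[3,5-bis(benzyloxy)phenyl]-2-[4-(benzyloxy)phenyl]-1H-inden-3-olate | [Na+].[O-]C1=C(c2ccc(OCc3ccccc3)cc2)[C@H](c2cc(OCc3ccccc3)cc(OCc3ccccc3)c2)c2c(OCc3ccccc3)cc(OCc3ccccc3)cc21 | intermediate
13 | (1R)-5,7-bis(benzyloxy)-1-[3,5-bis(benzyloxy)phenyl]-2-[4-(benzyloxy)phenyl]-1H-inden-3-yl trifluoromethanesulfonate | O=S(=O)(OC1=C(c2ccc(OCc3ccccc3)cc2)[C@H](c2cc(OCc3ccccc3)cc(OCc3ccccc3)c2)c2c(OCc3ccccc3)cc(OCc3ccccc3)cc21)C(F)(F)F | intermediate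
14 | [4-(benzyloxy)phenyl]lithium | [Li]c1ccc(OCc2ccccc2)cc1 | intermediate
15 | tributyl[4-(benzyloxy)phenyl]stannane | CCCC[Sn](CCCC)(CCCC)c1ccc(OCc2ccccc2)cc1 | intermediate
16 | [(1S)-5,7-bis(benzyloxy)-1-[3,5-bis(benzyloxy)phenyl]-2-[4-(benzyloxy)phenyl]-1H-inden-3-yl][4-(benzyloxy)phenyl]methanone | O=C(c1ccc(OCc2ccccc2)cc1)C1=C(c2ccc(OCc3ccccc3)cc2)[C@H](c2cc(OCc3ccccc3)cc(OCc3ccccc3)c2)c2c(OCc3ccccc3)cc(OCc3ccccc3)cc21 | intermediate
17 | [(1S)-1-(3,5-dihydroxyphenyl)-5,7-dihydroxy-2-(4-hydroxyphenyl)-1H-inden-3-yl](4-hydroxyphenyl)methanone | O=C(c1ccc(O)cc1)C1=C(c2ccc(O)cc2)[C@H](c2cc(O)cc(O)c2)c2c(O)cc(O)cc21 | intermediate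
18 | [(1R,2R,3R)-3-(3,5-dihydroxyphenyl)-4,6-dihydroxy-2-(4-hydroxyphenyl)-2,3-dihydro-1H-inden-1-yl](4-hydroxyphenyl)methanone | O=C(c1ccc(O)cc1)[C@H]1c2cc(O)cc(O)c2[C@@H](c2cc(O)cc(O)c2)[C@H]1c1ccc(O)cc1 | target

## Step count and risks

Total steps: 11. Longest linear sequence: 10 steps (steps 1–8, 10, 11); step 9 is a one-step side branch.

**Step 3 (ketoreductase on a bulky indenone).** No panel enzyme may accept 4 with high (R)-selectivity. The fallback sets out from 4 and uses an ene-reductase of the Old Yellow Enzyme family (NADP+, glucose dehydrogenase/glucose, buffer, 30 °C) to reduce the C2=C3 bond directly. It comes back to the route at 7, bypassing 5, 6 and step 4, and makes no new compound (F0). Ene-reductases are known to reduce 3-arylindenones with very high ee, but yeast enzymes give the (S)-series on simpler substrates, so a homologue or variant with the opposite facial preference would have to be found by screening.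

**Step 10 (carbonylative Stille on a hindered triflate).** Direct, non-carbonylative coupling or slow transmetalation may dominate, and any base would racemise 16. The fallback sets out from 13 and uses a Nozaki–Hiyama–Kishi coupling with 4-(benzyloxy)benzaldehyde (CrCl2, cat. NiCl2, DMF, rt; neutral, non-basic organochromium). This gives the allylic alcohol [(1S)-5,7-bis(benzyloxy)-1-[3,5-bis(benzyloxy)phenyl]-2-[4-(benzyloxy)phenyl]-1H-inden-3-yl][4-(benzyloxy)phenyl]methanol F1 as a mixture of carbinol epimers. Oxidation with Dess–Martin periodinane in CH2Cl2 without added base then comes back to the route at 16.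

**Step 11 (one-pot hydrogenation/hydrogenolysis).** The tetrasubstituted enone may reduce slowly once the phenols are free, the aryl ketone may over-reduce, or ee may erode. The fallback sets out from 16 and separates the two events. A homogeneous cationic iridium catalyst ([Ir(cod)(PCy3)(py)]BArF, H2 50 bar, CH2Cl2, rt) hydrogenates the C=C from the face anti to the aryl group without touching benzyl ethers. This gives [(1R,2R,3R)-4,6-bis(benzyloxy)-3-[3,5-bis(benzyloxy)phenyl]-2-[4-(benzyloxy)phenyl]-2,3-dihydro-1H-inden-1-yl][4-(benzyloxy)phenyl]methanone F2, which can be purified or recrystallised to upgrade dr and ee. A short, mild hydrogenolysis (H2 1 atm, Pd(OH)2/C, EtOAc–MeOH, rt) then comes back to the route at 18.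

## Further compounds

F0 | step 3 | none | none
F1 | step 10 | [(1S)-5,7-bis(benzyloxy)-1-[3,5-bis(benzyloxy)phenyl]-2-[4-(benzyloxy)phenyl]-1H-inden-3-yl][4-(benzyloxy)phenyl]methanol (carbinol epimers) | OC(c1ccc(OCc2ccccc2)cc1)C1=C(c2ccc(OCc3ccccc3)cc2)[C@H](c2cc(OCc3ccccc3)cc(OCc3ccccc3)c2)c2c(OCc3ccccc3)cc(OCc3ccccc3)cc21
F2 | step 11 | [(1R,2R,3R)-4,6-bis(benzyloxy)-3-[3,5-bis(benzyloxy)phenyl]-2-[4-(benzyloxy)phenyl]-2,3-dihydro-1H-inden-1-yl][4-(benzyloxy)phenyl]methanone | O=C(c1ccc(OCc2ccccc2)cc1)[C@H]1c2cc(OCc3ccccc3)cc(OCc3ccccc3)c2[C@@H](c2cc(OCc3ccccc3)cc(OCc3ccccc3)c2)[C@H]1c1ccc(OCc2ccccc2)cc1
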